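**Retrosynthetic overview**
- The C(=O)–CH2–CH2 link is disconnected to a (Z)-aurone. One reductive step saturates the exocyclic C=C and cuts the furanone C2–O bond, which returns the ketone, its α-CH2 and the free 2'-OH without any phenol protection or separate enone reduction.
- The aurone is assembled in one flask from an α-chloro-2,4-dihydroxyacetophenone and a catechol-derived benzaldehyde bis-ether: furanone closure, aldol-type condensation, aromatic Claisen (prenyl) and propargyl Claisen/oxa-6π (2H-pyran).
- The bis-ether comes from 3,4-dihydroxybenzaldehyde by 4-O-propargylation (Cu), then 3-O-tert-allylation (Pd).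
- Ring order: both benzene rings are bought. The temporary furanone and the 2H-pyran are formed together in step 4, and the furanone is opened in step 5.

Assumption: the target has no stereocentre and no stereogenic double bond, so the compound as drawn is the only stereoisomer to be made.

**Route**

Step 1
Reactants: 1 3,4-dihydroxybenzaldehyde; 2 3-chloro-3-methylbut-1-yne
Product: 3 3-hydroxy-4-[(2-methylbut-3-yn-2-yl)oxy]benzaldehyde
Conditions: 2 (1.1 equiv), DBU (1.05 equiv), CuCl2·2H2O (1 mol%), MeCN, −5 to 0 °C
Reagents that add atoms: none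
Why: Copper-catalysed propargylic etherification (Godfrey conditions) alkylates only the 4-OH, because it is para to the formyl group, about two pKa units more acidic than the 3-OH and so the only phenoxide present with one equivalent of base; no stereocentre is formed.

Step 2
Reactants: 4 2-methylbut-3-en-2-ol
Product: 5 methyl 2-methylbut-3-en-2-yl carbonate
Conditions: n-BuLi (1.05 equiv), THF, −78 °C; ClCO2Me (1.1 equiv), −78 °C to rt
Reagents that add atoms: methyl chloroformate COC(=O)Cl
Why: O-acylation of the lithium alkoxide of the tertiary allylic alcohol with a chloroformate is the standard preparation of the carbonate used for Pd-mediated reverse prenylation; no stereocentre is formed.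

Step 3
Reactants: 3 3-hydroxy-4-[(2-methylbut-3-yn-2-yl)oxy]benzaldehyde; 5 methyl 2-methylbut-3-en-2-yl carbonate
Product: 6 3-[(2-methylbut-3-en-2-yl)oxy]-4-[(2-methylbut-3-yn-2-yl)oxy]benzaldehyde
Conditions: 5 (1.5 equiv), Pd(PPh3)4 (3 mol%), THF, 0 °C to rt
Reagents that add atoms: none
Why: Tsuji–Trost O-allylation, in which decarboxylative ionisation of 5 gives a 1,1-dimethyl-π-allylpalladium methoxide, methoxide deprotonates the phenol, and the phenoxide attacks the more substituted allyl terminus under kinetic control to give the tertiary (reverse-prenyl) ether; no stereocentre is formed.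

Step 4
Reactants: 6 3-[(2-methylbut-3-en-2-yl)oxy]-4-[(2-methylbut-3-yn-2-yl)oxy]benzaldehyde; 7 2-chloro-1-(2,4-dihydroxyphenyl)ethan-1-one
Product: 11 (2Z)-6-hydroxy-2-{[8-hydroxy-2,2-dimethyl-7-(3-methylbut-2-en-1-yl)-2H-chromen-6-yl]methylidene}-1-benzofuran-3(2H)-one, via 6-hydroxy-1-benzofuran-3(2H)-one 8 (not isolated), via bis-ether aurone 9 (not isolated), via prenylphenol aurone 10 (not isolated)
Conditions: 7 (1.1 equiv), NaOAc (3 equiv), degassed DMF, 70 °C (3 h), then 150 °C (6 h)
Reagents that add atoms: none
Why: Proposed new method: acetate closes 7 to the coumaranone 8 (intramolecular Williamson etherification), whose acidic C2–H2 condenses with aldehyde 6 to the thermodynamic Z-aurone 9 (Knoevenagel-type aurone condensation, geometry erased in step 5), and at 150 °C the tertiary allyl ether moves to the only free ortho carbon as a prenyl group to give 10 (aromatic Claisen) while the tertiary propargyl ether closes the 2H-pyran at its only free ortho carbon (propargyl Claisen, 1,5-H shift, oxa-6π electrocyclisation), the weakly basic acetate/acetic acid buffer in DMF leaving the simple phenols protonated so that the pericyclic steps run as under neutral conditions; the closest known reactions are the NaOAc cyclisation of ω-chloro-2,4-dihydroxyacetophenone to 6-hydroxycoumaranone with its condensation to aurones, and the thermal chromene synthesis from aryl 1,1-dimethylpropargyl ethers.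

Step 5
Reactants: 11 (2Z)-6-hydroxy-2-{[8-hydroxy-2,2-dimethyl-7-(3-methylbut-2-en-1-yl)-2H-chromen-6-yl]methylidene}-1-benzofuran-3(2H)-one
Product: 12 1-(2,4-dihydroxyphenyl)-3-[8-hydroxy-2,2-dimethyl-7-(3-methylbut-2-en-1-yl)-2H-chromen-6-yl]propan-1-one
Conditions: SmI2 (4.5 equiv), MeOH (20 equiv), THF, −78 to 0 °C; aq NH4Cl
Reagents that add atoms: none
Why: Proposed new method: SmI2 first delivers two electrons to the aurone enone (conjugate reduction, MeOH protonation to the 2-benzylcoumaranone) and then two more to this α-aryloxy ketone, whose ketyl expels the ring phenoxide by C2–O scission to give the samarium enolate of the dihydrochalcone, while the prenyl and chromene alkenes and the electron-rich, phenoxide-bearing product ketone are not reduced by SmI2 without HMPA; the closest known reactions are the SmI2 conjugate reduction of chalcones and the Molander SmI2 cleavage of α-alkoxy and α-aryloxy ketones, and no stereocentre remains.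

**Compound list**

1 | 3,4-dihydroxybenzaldehyde | O=Cc1ccc(O)c(O)c1 | starting material
2 | 3-chloro-3-methylbut-1-yne | CC(C)(Cl)C#C | starting material
3 | 3-hydroxy-4-[(2-methylbut-3-yn-2-yl)oxy]benzaldehyde | O=Cc1ccc(OC(C)(C)C#C)c(O)c1 | intermediate
4 | 2-methylbut-3-en-2-ol | CC(C)(O)C=C | starting material
5 | methyl 2-methylbut-3-en-2-yl carbonate | COC(=O)OC(C)(C)C=C | intermediate
6 | 3-[(2-methylbut-3-en-2-yl)oxy]-4-[(2-methylbut-3-yn-2-yl)oxy]benzaldehyde | O=Cc1ccc(OC(C)(C)C#C)c(OC(C)(C)C=C)c1 | intermediate
7 | 2-chloro-1-(2,4-dihydroxyphenyl)ethan-1-one | O=C(CCl)c1ccc(O)cc1O | starting material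
8 | 6-hydroxy-1-benzofuran-3(2H)-one (not isolated) | O=C1COc2cc(O)ccc12 | intermediate
9 | bis-ether aurone: (2Z)-6-hydroxy-2-({3-[(2-methylbut-3-en-2-yl)oxy]-4-[(2-methylbut-3-yn-2-yl)oxy]phenyl}methylidene)-1-benzofuran-3(2H)-one (not isolated) | O=C1/C(=C/c2ccc(OC(C)(C)C#C)c(OC(C)(C)C=C)c2)Oc2cc(O)ccc12 | intermediate
10 | prenylphenol aurone: (2Z)-6-hydroxy-2-({3-hydroxy-2-(3-methylbut-2-en-1-yl)-4-[(2-methylbut-3-yn-2-yl)oxy]phenyl}methylidene)-1-benzofuran-3(2H)-one (not isolated) | O=C1/C(=C/c2ccc(OC(C)(C)C#C)c(O)c2CC=C(C)C)Oc2cc(O)ccc12 | intermediate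
11 | (2Z)-6-hydroxy-2-{[8-hydroxy-2,2-dimethyl-7-(3-methylbut-2-en-1-yl)-2H-chromen-6-yl]methylidene}-1-benzofuran-3(2H)-one | O=C1/C(=C/c2cc3C=CC(C)(C)Oc3c(O)c2CC=C(C)C)Oc2cc(O)ccc12 | intermediate
12 | 1-(2,4-dihydroxyphenyl)-3-[8-hydroxy-2,2-dimethyl-7-(3-methylbut-2-en-1-yl)-2H-chromen-6-yl]propan-1-one | CC(C)=CCc1c(CCC(=O)c2ccc(O)cc2O)cc2c(c1O)OC(C)(C)C=C2 | target

**Step count**

Total steps: 5. Longest linear sequence: 4 (1 → 3 → 6 → 11 → 12); step 2 is a one-step side branch that makes reagent 5.

**Steps most likely to fail, with fallbacks**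

Step 4 is the riskiest. The coumaranone may self-condense or oxidise, the aurone may react with its new ortho-prenyl group (hetero-Diels–Alder or ene) at 150 °C, and the freed phenol next to the propargyl ether may add to the alkyne. The fallback sets out from 6 and comes back at 11. Compound 6 is heated alone (N,N-diethylaniline, 180 °C, or DMF, 150 °C) so that both Claisen rearrangements and the electrocyclisation run on the simple aldehyde, giving 8-hydroxy-2,2-dimethyl-7-(3-methylbut-2-en-1-yl)-2H-chromene-6-carbaldehyde F1. Separately, 7 is closed to 8 with NaOAc in refluxing MeOH and isolated. F1 and 8 are then condensed on neutral alumina in CH2Cl2 at rt to give 11. The two rings are then made in separate flasks, and no aurone or base is heated to 150 °C.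

Step 5 is next. The reduction may stop at the 2-benzylcoumaranone, give reductive dimers of the enone, or over-reduce the product ketone. The fallback sets out from 11 and comes back at 12, splitting the four-electron reduction into two different reactions. A copper hydride conjugate reduction (Cu(OAc)2, 1,2-bis(diphenylphosphino)benzene, PMHS, t-BuOH, toluene, rt; fluoride work-up to free the phenols) gives racemic 6-hydroxy-2-{[8-hydroxy-2,2-dimethyl-7-(3-methylbut-2-en-1-yl)-2H-chromen-6-yl]methyl}-1-benzofuran-3(2H)-one F2. Zinc dust with NH4Cl in aqueous EtOH at 70 °C then cleaves the α-aryloxy ketone C–O bond to give 12, and the stereocentre of F2 disappears.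

Step 3 is third. The hindered 3-OH next to a tertiary ether may react slowly, the linear prenyl ether or C-allylation may compete, and the alkyne may interfere with Pd. The fallback sets out from 3 and comes back at 11, building the pyran first. Heating 3 (DMF, 150 °C) gives 8-hydroxy-2,2-dimethyl-2H-chromene-6-carbaldehyde F3. Its only phenol is alkylated with 2 (DBU, cat. CuCl2, MeCN, 0 °C) to 2,2-dimethyl-8-[(2-methylbut-3-yn-2-yl)oxy]-2H-chromene-6-carbaldehyde F4. Lindlar semihydrogenation (H2, Pd/CaCO3–Pb, quinoline, EtOAc) gives 2,2-dimethyl-8-[(2-methylbut-3-en-2-yl)oxy]-2H-chromene-6-carbaldehyde F5. F5 and 7 under the conditions of step 4 (NaOAc, DMF, 70 then 150 °C; furanone closure, condensation and aromatic Claisen to C7) give 11.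

**Further compounds**

F1 | step 4 | 8-hydroxy-2,2-dimethyl-7-(3-methylbut-2-en-1-yl)-2H-chromene-6-carbaldehyde | O=Cc1cc2C=CC(C)(C)Oc2c(O)c1CC=C(C)C
F2 | step 5 | 6-hydroxy-2-{[8-hydroxy-2,2-dimethyl-7-(3-methylbut-2-en-1-yl)-2H-chromen-6-yl]methyl}-1-benzofuran-3(2H)-one (racemic) | O=C1C(Cc2cc3C=CC(C)(C)Oc3c(O)c2CC=C(C)C)Oc2cc(O)ccc12
F3 | step 3 | 8-hydroxy-2,2-dimethyl-2H-chromene-6-carbaldehyde | O=Cc1cc(O)c2OC(C)(C)C=Cc2c1
F4 | step 3 | 2,2-dimethyl-8-[(2-methylbut-3-yn-2-yl)oxy]-2H-chromene-6-carbaldehyde | O=Cc1cc(OC(C)(C)C#C)c2OC(C)(C)C=Cc2c1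
F5 | step 3 | 2,2-dimethyl-8-[(2-methylbut-3-en-2-yl)oxy]-2H-chromene-6-carbaldehyde | O=Cc1cc(OC(C)(C)C=C)c2OC(C)(C)C=Cc2c1
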